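(The data were computed for an exercise; noise was put on by code.)

**The decision.** I decided to book every mole of D, the limiting reagent, in one ledger and to run that ledger on one quantity.

| setting | epsilon | eta | cedar | elm | larch | alder |
|---|---|---|---|---|---|---|
| D | 0.41 M | 0.62 M | 0.83 M | 0.83 M | 0.83 M | 0.83 M |
| temperature | −5 °C | 17 °C | 5 °C | 25 °C |  | −15 °C |
| remark | run made earlier | run made earlier |  |  | at 25 °C until 4.0 h, from then on at −15 °C |  |
| time |  |  | 6.0 h | 6.0 h | 6.0 h | 6.0 h |

epsilon run (percent of the D charged)

| time / h | G / % |
|---|---|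
| 0.500 | 0.7 |
| 1.33 | 0.3 |
| 2.50 | 0 |
| 4.00 | 1.7 |
| 6.00 | 0.6 |

eta run (percent of the D charged)

| time / min | G / % |
|---|---|
| 12.0 | 0.9 |
| 30.0 | 3.2 |
| 50.0 | 2.2 |
| 80.0 | 8.8 |
| 120 | 17.2 |

(readings scatter by 1 percentage point)

- the flask that comes out highest in amount of G, in percent of the D charged, or "all alike" when all lie within 1.5 percentage points (cedar / elm / larch / alder / all alike)
- G at the end, in percent of the D charged, cedar
- G at the end, in percent of the D charged, elm
- G at the end, in percent of the D charged, larch
- G at the end, in percent of the D charged, alder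

- in percentages every species weighs as the D in it: one J counts as two
- for G the X are counted in
- as a solid, counted per litre of solution: X
- what may be going on: D -> E; E <-> G; E <-> L; X <-> G; 2 D -> J

**First entries.** Eta's G rises with a lag, from 0.9 % at 12.0 min to 17.2 % at 120 min, as the output of two first-order lags in series does. So I booked D → E → G with one step constant k for both lags. With x = kt, [D] keeps e^−x of its start, E holds x e^−x, and G gets the remainder.

**Going round.** For small x, G is half of x squared, so eta's last reading gives a first x of 0.587. But the thinning of D and E's own drain into G together lower G by about e^(−2x/3), so x is that first value times e^(x/3). Putting x back in gave 0.713, and once more 0.744. Divided by eta's 120 min, that gives the step constant k, the rate constant shared by both lags, 0.372 /h at 17 °C. Epsilon's last two readings, weighted as a line in t squared, gave me 0.0251 /h at −5 °C. They lie close to the scatter, so the apparent activation energy of 79.3 kJ/mol is poorly bounded.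

**My books.** Scaled to 25 °C, k is 0.899 /h, so elm reaches x = 5.39 and G 97.1 %. Cedar gets 0.0901 /h and G 10.3 %. Alder gets 0.00632 /h and G 0.0702 %. Larch books 87.4 % by 4.0 h. After that its time constant of 158 h far exceeds the 2.00 h remaining, so I held larch there. The runs read nothing of L or J, so those entries stayed open, and whatever they hold comes out of my G. I committed to elm as highest.

**The forecast.** It named elm, with cedar 10 %, elm 75 %, larch 68 % and alder 0.2 %. Its elm and larch stand below mine, and it says of them: “I discount the warm flasks and keep their ranges wide”.

**The result.** The flasks gave cedar 8.89 %, elm 89.0 %, larch 80.4 % and alder 0.0457 %, so elm came out highest.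

    D → E (k = 4.76 × 10⁻⁴ /s, Ea = 80.0 kJ/mol)
    E ⇌ G (K = 10.0, k = 1.64 × 10⁻⁴ /s, Ea = 89.0 kJ/mol, ΔH = −42.0 kJ/mol)
    E ⇌ L (K = 4.10, k = 8.27 × 10⁻⁶ /s, Ea = 108 kJ/mol, ΔH = −47.0 kJ/mol)
    X ⇌ G, rate k4*(cs4 - [G]) while solid is left; crystals form when [G] > cs4 (solubility = 9.00 mM, k = 0.00265 /s)
    2 D → J (k = 1.60 × 10⁻⁵ /M/s, Ea = 79.0 kJ/mol)
    (constants at 25 °C)

**Elm's close.** In elm, D → E ran first, with half of its turnover done by 0.397 h, and at 3.00 h D stood at 0.555 % while E held 23.0 %. Through the remaining hours E fell to 3.88 % as G rose, 87.7 % of the charge standing as X. Beside G, elm's E, L and J hold 11.0 %, and my k-ledger's G stood 8.1 percentage points above the flask. Elm repeated at 10 °C has k = 0.165 /h, so the ledger gives G 26.1 %, and that flask held 23.2 %.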